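A direct plan would take 2,6-dibromo-4-methylphenol A1, turn one of its two equivalent C–Br bonds into C–OH by a CuI-catalysed hydroxylation steered by a borate tether, and brominate the resulting 3-bromo-5-methylbenzene-1,2-diol A2 twice with Br2.
The tethered mono-hydroxylation would be its weakest step: it would have no precedent, single against double hydroxylation and hydrodebromination would be left to chance, and a catechol would sit with copper and base at 100 °C.
The closing dibromination would be the second: Br2 also oxidizes catechols to o-quinones and can attack the benzylic methyl group, and this would be risked on the last intermediate.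
Third, the plan would destroy a C–Br bond that the target needs and rebuild it later, so half of its steps would add no net complexity.

**Plan of the new route**
With the target numbered C1(OH), C2(OH), C3(Br), C4(Br), C5(CH3), C6(Br), the retrosynthesis cuts the ring bonds C2–C3 and C1–C6.
The diene C3–C6 is the carbon chain of perbrominated 3-methylthiophene; C1–C2 comes from the ketene bis(silyl) acetal of glycolic acid, a masked dioxygenated alkyne.
The benzene ring arises last, in one operation: [4+2] cycloaddition to the thiophene 1,1-dioxide, loss of SO2, unmasking of the ketone hydrate.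
Enabling feature: C1 and C2 are flanked on both sides by C–Br carbons and end as two identical C–OH groups, so either orientation of addition gives the same arene.
All three C–Br bonds and both C–O bonds are bought, so no hydroxylation of an aryl bromide and no bromination of a catechol occurs.

Key step: step 2

Remark: both starting materials are taken as catalogue compounds; the intermediates of the key step that are not isolated are racemic and are written in the expected orientation of addition.

**Step 1**
Reactants: 1 2,3,5-tribromo-4-methylthiophene
Product: 3 2,3,5-tribromo-4-methylthiophene 1,1-dioxide, via thiophene 1-oxide 2 (not isolated)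
Conditions: H2O2·urea (5 equiv), (CF3CO)2O (5 equiv), MeCN, 0 °C to rt
Reagents that add atoms: hydrogen peroxide–urea, OO.NC(N)=O; its oxygen is transferred as peroxytrifluoroacetic acid, OOC(=O)C(F)(F)F
Why: Electrophilic S-oxidation of a thiophene by a peracid, running through the S-oxide 2 to the S,S-dioxide; the strongly electrophilic CF3CO3H is chosen because three bromines lower the nucleophilicity of sulfur, the reaction type is known for tetrabromo- and tetrachlorothiophene, the vinylic C–Br bonds and the methyl group are inert to the peracid, the fully substituted diene of 3 is shielded from self-dimerization, and 3 has no stereocentre.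

**Step 2**
Reactants: 3 2,3,5-tribromo-4-methylthiophene 1,1-dioxide; 4 1,1,2-tris(trimethylsilyloxy)ethene
Product: 8 3,4,6-tribromo-5-methylbenzene-1,2-diol, via bridged sulfone adduct 5 (not isolated), via tris(silyloxy)cyclohexadiene 6 (not isolated), via hydroxydienone 7 (not isolated)
Conditions: 4 (1.5 equiv), toluene, 0 °C to rt then 50 °C, Ar sweep; then 1 M HCl (aq), THF, rt, Ar
Reagents that add atoms: none
Why: Inverse-electron-demand [4+2] cycloaddition of the electron-poor ring diene of 3, held s-cis by the five-membered ring, with the electron-rich ketene bis(silyl) acetal 4 should give the 7-thiabicyclo[2.2.1]heptene 7,7-dioxide 5, which loses SO2 by cheletropic extrusion to the cyclohexa-1,3-diene 6; aqueous acid then cleaves the three Si–O bonds, the freed ketone hydrate collapses to ketone 7, and 7, the keto tautomer of the catechol, enolizes irreversibly to 8 with both oxygens coming from 4. The closest known reaction type is the cycloaddition–SO2 extrusion–elimination sequence of tetrachloro- and tetrabromothiophene 1,1-dioxide with enol ethers and other electron-rich alkenes to give benzenes, together with the use of 1,1,2-trialkoxyethenes as dioxygenated-alkyne equivalents in inverse-demand Diels–Alder reactions. The benzene ring is the only ring closed, by an intermolecular [4+2] that forms the C1–C6 and C2–C3 bonds of 8, and it becomes aromatic only after SO2 and the silyl groups have left. The stereocentres of 5, 6 and 7 (bridgeheads and CH–O carbon) are transient and are erased on aromatization, so none has to be controlled. No regioselectivity is needed, because both carbons of 4 end as C–OH and the opposite orientation of addition leads to the same arene, and no wrong elimination is open to 6, since its ketal carbon bears no hydrogen and only the CH–O hydrogen can be lost. The selectivity that is needed is cycloaddition over conjugate addition–elimination at a vinylic C–Br, which the locked s-cis diene and the concerted pathway of the neutral ketene acetal should secure, while the Ar sweep removes SO2 before it can consume 4.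

**Compound list**
1 | 2,3,5-tribromo-4-methylthiophene | Cc1c(Br)sc(Br)c1Br | starting material
2 | 2,3,5-tribromo-4-methylthiophene 1-oxide | CC1=C(Br)S(=O)C(Br)=C1Br | intermediate
3 | 2,3,5-tribromo-4-methylthiophene 1,1-dioxide | CC1=C(Br)S(=O)(=O)C(Br)=C1Br | intermediate
4 | 1,1,2-tris(trimethylsilyloxy)ethene | C[Si](C)(C)OC=C(O[Si](C)(C)C)O[Si](C)(C)C | starting material
5 | 1,2,4-tribromo-3-methyl-5,5,6-tris(trimethylsilyloxy)-7-thiabicyclo[2.2.1]hept-2-ene 7,7-dioxide (racemic, configuration at C6 not defined) | CC1=C(Br)C2(Br)C(O[Si](C)(C)C)C(O[Si](C)(C)C)(O[Si](C)(C)C)C1(Br)S2(=O)=O | intermediate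
6 | 1,2,4-tribromo-3-methyl-5,5,6-tris(trimethylsilyloxy)cyclohexa-1,3-diene (racemic) | CC1=C(Br)C(O[Si](C)(C)C)(O[Si](C)(C)C)C(O[Si](C)(C)C)C(Br)=C1Br | intermediate
7 | 2,4,5-tribromo-6-hydroxy-3-methylcyclohexa-2,4-dien-1-one (racemic) | O=C1C(Br)=C(C)C(Br)=C(Br)C1O | intermediate
8 | 3,4,6-tribromo-5-methylbenzene-1,2-diol | Cc1c(Br)c(O)c(O)c(Br)c1Br | target

**Count and risks**
Total steps: 2. Longest linear sequence: 2 steps. The route has only two steps, so both are ranked, the key step first.

Step 2 (riskiest). The ketene acetal may add to the diene in a stepwise, polar manner and then expel bromide or transfer silicon, giving conjugate addition–elimination instead of ring closure, or it may be consumed by the SO2 that is released. The fallback sets out from 3 and comes back to the route at 8. A thermal Diels–Alder reaction of 3 with the non-nucleophilic dienophile vinylene carbonate, 1,3-dioxol-2-one, in o-xylene at 130 °C, a dienophile known to add to perhalogenated inverse-demand dienes, would pass through the bridged sulfone 4,5,7-tribromo-6-methyl-3a,4,7,7a-tetrahydro-4,7-epithio-1,3-benzodioxol-2-one 8,8-dioxide F1 and, after loss of SO2, give cis-4,5,7-tribromo-6-methyl-3a,7a-dihydro-1,3-benzodioxol-2-one F2. Methanolysis with catalytic K2CO3 in MeOH at 0 °C would give cis-3,4,6-tribromo-5-methylcyclohexa-3,5-diene-1,2-diol F3. Oxidation of one carbinol with IBX, 2-iodoxybenzoic acid, in DMSO at rt, followed by a Na2S2O4 work-up to reduce any o-quinone, would give hydroxydienone 7 or its regioisomer 2,3,5-tribromo-6-hydroxy-4-methylcyclohexa-2,4-dien-1-one F4, and either one enolizes to 8.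

Step 1. The sulfur atom, deactivated by three bromines, may resist the second oxidation, so that conversion stalls or the peracid is spent in side reactions. The fallback sets out from 1 and comes back to the route at 3. Double bromine–lithium exchange at the two α-positions with n-BuLi, 2.1 equiv, in THF at −78 °C would give 3-bromo-2,5-dilithio-4-methylthiophene F5, and a quench with Me3SiCl would give 3-bromo-4-methyl-2,5-bis(trimethylsilyl)thiophene F6, an electron-richer thiophene of the class that mCPBA in CH2Cl2 at rt oxidizes smoothly. The product would be 3-bromo-4-methyl-2,5-bis(trimethylsilyl)thiophene 1,1-dioxide F7, and ipso-bromodesilylation of both C–Si bonds with Br2 and AgBF4 in CH2Cl2 at 0 °C would return 3.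

**Further compounds**
F1 | step 2 | 4,5,7-tribromo-6-methyl-3a,4,7,7a-tetrahydro-4,7-epithio-1,3-benzodioxol-2-one 8,8-dioxide (racemic) | O=C1OC2C(O1)C3(Br)C(C)=C(Br)C2(Br)S3(=O)=O
F2 | step 2 | cis-4,5,7-tribromo-6-methyl-3a,7a-dihydro-1,3-benzodioxol-2-one (racemic) | O=C1O[C@H]2C(Br)=C(Br)C(C)=C(Br)[C@H]2O1
F3 | step 2 | cis-3,4,6-tribromo-5-methylcyclohexa-3,5-diene-1,2-diol (racemic) | O[C@H]1C(Br)=C(Br)C(C)=C(Br)[C@H]1O
F4 | step 2 | 2,3,5-tribromo-6-hydroxy-4-methylcyclohexa-2,4-dien-1-one (racemic) | O=C1C(Br)=C(Br)C(C)=C(Br)C1O
F5 | step 1 | 3-bromo-2,5-dilithio-4-methylthiophene | Cc1c([Li])sc([Li])c1Br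
F6 | step 1 | 3-bromo-4-methyl-2,5-bis(trimethylsilyl)thiophene | Cc1c([Si](C)(C)C)sc([Si](C)(C)C)c1Br
F7 | step 1 | 3-bromo-4-methyl-2,5-bis(trimethylsilyl)thiophene 1,1-dioxide | CC1=C([Si](C)(C)C)S(=O)(=O)C([Si](C)(C)C)=C1Br
A1 | direct plan | 2,6-dibromo-4-methylphenol | Cc1cc(Br)c(O)c(Br)c1
A2 | direct plan | 3-bromo-5-methylbenzene-1,2-diol | Cc1cc(O)c(O)c(Br)c1
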